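Readings and results come from a simulation for substances that don't exist, noise included.

The south-west run was charged with 4.35 times the starting material of the north-east run, yet at 15.0 min both stand at nearly the same fraction of their charge, 55.8 % and 56.5 % target, with 0.4 % and 0.3 % of the starting material left.

| flask | starting material | coupling partner | protic impurity | remark | time |
|---|---|---|---|---|---|
| north-east | 0.069 M | 0.468 M | 0.078 M | run made earlier |  |
| south-west | 0.30 M | 0.468 M | 0.078 M | run made earlier |  |
| summer | 0.060 M | 0.468 M | 0.0780 M |  | 30 min |
| dusk | 0.26 M | 0.468 M | 0.0780 M |  | 15 min |

- north-east (time / min: target / %, starting material / %): 1.33: 53.4, 5.2; 2.00: 55.5, 2.4; 3.00: 56.6, 0; 4.00: 56.8, 0; 6.00: 56.2, 0.3; 10.0: 55.2, 1.0; 15.0: 55.8, 0.4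
- south-west (time / min: target / %, starting material / %): 0.833: 42.6, 22.9; 2.50: 54.7, 2.0; 4.00: 56.6, 0.7; 6.00: 56.1, 0; 10.0: 56.4, 0; 12.0: 56.2, 0.4; 15.0: 56.5, 0.3

(readings scatter by 0.5 percentage points)

* which one finishes higher in amount of target, in percent of the starting material charged ("neither" within 2 percentage points) (summer / dusk / neither)
* amount of target at the end, in percent of the starting material charged, summer
* amount of target at the end, in percent of the starting material charged, dusk

- a reading or a percentage of target counts all its forms, free or not

We take the mean of those two readings, 56.1 %, and carry it as the target share, the fraction of consumed starting material that ends as target. One doubt is that a plateau says little about the way there. But the south-west run at 0.833 min has 42.6 % target from 77.1 % consumed, a reading of 55.3 %, so the share stays close to its final value while the reaction runs.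

A second doubt is that the protic impurity takes a fixed amount, one for one. Its charge equals 1.13 of the starting material in the north-east run and 0.260 in the south-west run, yet the plateaus match, so we drop that picture.

Both new flasks keep the same coupling partner and impurity charges. Dusk lies between the two runs in starting material, and summer lies slightly below them, at 0.870 of the north-east charge. The south-west run was down to 2.0 % starting material by 2.50 min, well before the asked times, so we take each charge as consumed.

The last doubt is that summer runs to 30 min, past every reading. The north-east run slipped from 56.8 % to 55.8 % after 4.00 min, and that slope carried to summer's end costs 1.4 percentage points, still under the margin. So we commit to 56.1 % for both flasks, with no winner.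

The forecast gives 56 % for summer and 56.2 % for dusk, so neither, reading the constant share as “parallel pathways of the same order, with selectivity independent of concentration”.

The simulation gives 56.1 % for summer and 56.3 % for dusk, so the answer is neither.

    crystals ⇌ target, rate k1*(cs1 - [target]) while solid is left; crystals form when [target] > cs1 (solubility = 11.0 mM, k = 0.0850 s⁻¹)
    starting material + coupling partner → isomer of the product (k = 0.0250 M⁻¹ s⁻¹)
    starting material + protic impurity → quenched substrate (k = 0.0800 M⁻¹ s⁻¹)
    starting material + coupling partner → target (k = 0.0490 M⁻¹ s⁻¹)

In dusk at 0.330 min, starting material went to target 2.0 times as fast as to isomer of the product (the selectivity factor). Dusk ends with 28.7 % isomer of the product, 15.0 % quenched substrate and 0 % starting material, beside its 56.3 % target. The neighbour of dusk charged with 1.0 M of starting material has consumed 54.6 % of it at 15.0 min, so the share gives 30.7 % target, and that flask holds 31.0 %.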